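**Retrosynthetic overview**
1. Target ⇐ hydrogenolysis of its tri-O-benzyl ether. Pyranone ring C is closed last (Baker–Venkataraman rearrangement, acid cyclodehydration) from a hexasubstituted 2-hydroxyacetophenone whose only free phenol becomes O1; this fixes the 6-OMe/8-pyrrolidinyl pattern.
2. Acetyl group ⇐ Br/Li exchange on an aryl bromide plus a Weinreb amide; N-methyl ⇐ reductive methylation.
3. The single stereocentre ⇐ imine reductase (IRED) reduction of a 2-aryl-1-pyrroline to the (R)-2-arylpyrrolidine.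
4. Pyrroline ring (first ring made) ⇐ Staudinger/aza-Wittig closure of a γ-azido aryl ketone ⇐ aryllithium + 4-chlorobutanoyl Weinreb amide.
5. Ring A ⇐ symmetric dibromide of 1,3-bis(benzyloxy)-2-methoxy-5-(methoxymethoxy)benzene ⇐ methyl 3,5-dihydroxy-4-methoxybenzoate (Dakin-type oxidation adds the fourth oxygen). Ring order: pyrroline/pyrrolidine, then ring C.

Assumption: the SMILES encodes (R) at C-2 of the pyrrolidine (priorities N > aryl > ring CH2 > H); all intermediates are named on that basis.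

**Route**

Step 1
Reactants: 1 methyl 3,5-dihydroxy-4-methoxybenzoate
Product: 2 methyl 3,5-bis(benzyloxy)-4-methoxybenzoate
Conditions: BnBr (2.3 equiv), K2CO3, DMF, 60 °C
Reagents that add atoms: benzyl bromide, BrCc1ccccc1
Why: Williamson ether synthesis on the two equivalent phenols gives benzyl ethers that survive the later acid, base and organolithium steps and leave by hydrogenolysis at the end.

Step 2
Reactants: 2 methyl 3,5-bis(benzyloxy)-4-methoxybenzoate
Product: 3 [3,5-bis(benzyloxy)-4-methoxyphenyl]methanol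
Conditions: LiAlH4, THF, 0 °C to rt
Reagents that add atoms: none
Why: Hydride reduction of the ester to the primary benzylic alcohol leaves the aryl ethers untouched.

Step 3
Reactants: 3 [3,5-bis(benzyloxy)-4-methoxyphenyl]methanol
Product: 4 3,5-bis(benzyloxy)-4-methoxybenzaldehyde
Conditions: MnO2 (activated, excess), CH2Cl2, rt
Reagents that add atoms: none
Why: Chemoselective benzylic alcohol oxidation with MnO2 stops cleanly at the aldehyde.

Step 4
Reactants: 4 3,5-bis(benzyloxy)-4-methoxybenzaldehyde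
Product: 6 3,5-bis(benzyloxy)-4-methoxyphenol, via aryl formate 5 (not isolated)
Conditions: mCPBA, NaHCO3, CH2Cl2, 0 °C to rt; then K2CO3 (cat.), MeOH, rt
Reagents that add atoms: 3-chloroperbenzoic acid (mCPBA), OOC(=O)c1cccc(Cl)c1
Why: Baeyer–Villiger (Dakin-type) oxidation, in which the electron-rich para-alkoxy aryl group migrates in preference to hydrogen, gives the aryl formate, and methanolysis frees the phenol.

Step 5
Reactants: 6 3,5-bis(benzyloxy)-4-methoxyphenol
Product: 7 1,3-bis(benzyloxy)-2-methoxy-5-(methoxymethoxy)benzene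
Conditions: MOMCl, i-Pr2NEt, CH2Cl2, 0 °C to rt
Reagents that add atoms: chloromethyl methyl ether, COCCl
Why: O-alkylation to the MOM acetal marks the oxygen that will become O1 with an acid-labile group orthogonal to the benzyl ethers.

Step 6
Reactants: 7 1,3-bis(benzyloxy)-2-methoxy-5-(methoxymethoxy)benzene
Product: 8 1,3-bis(benzyloxy)-4,6-dibromo-2-methoxy-5-(methoxymethoxy)benzene
Conditions: NBS (2.1 equiv), DMF, 0 °C to rt, dark
Reagents that add atoms: N-bromosuccinimide, O=C1CCC(=O)N1Br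
Why: Electrophilic aromatic bromination takes the only two free ring positions, which are symmetry-equivalent and each activated by two ortho and one para oxygen.

Step 7
Reactants: 8 1,3-bis(benzyloxy)-4,6-dibromo-2-methoxy-5-(methoxymethoxy)benzene; 9 4-chloro-N-methoxy-N-methylbutanamide
Product: 11 1-[2,4-bis(benzyloxy)-5-bromo-3-methoxy-6-(methoxymethoxy)phenyl]-4-chlorobutan-1-one, via aryllithium 10 (not isolated)
Conditions: n-BuLi (1.0 equiv), THF, −78 °C; then 9, −78 to −30 °C; aq. NH4Cl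
Reagents that add atoms: none
Why: Bromine–lithium exchange on one of two equivalent bromides followed by Weinreb ketone synthesis, where the chelated tetrahedral adduct prevents over-addition and the cold conditions spare the alkyl chloride.

Step 8
Reactants: 11 1-[2,4-bis(benzyloxy)-5-bromo-3-methoxy-6-(methoxymethoxy)phenyl]-4-chlorobutan-1-one
Product: 12 4-azido-1-[2,4-bis(benzyloxy)-5-bromo-3-methoxy-6-(methoxymethoxy)phenyl]butan-1-one
Conditions: NaN3, NaI (cat.), DMF, 60 °C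
Reagents that add atoms: sodium azide, [Na+].[N-]=[N+]=[N-]
Why: SN2 displacement of the primary chloride by azide (iodide catalysis) introduces the nitrogen without acid or strong base.

Step 9
Reactants: 12 4-azido-1-[2,4-bis(benzyloxy)-5-bromo-3-methoxy-6-(methoxymethoxy)phenyl]butan-1-one
Product: 14 5-[2,4-bis(benzyloxy)-5-bromo-3-methoxy-6-(methoxymethoxy)phenyl]-3,4-dihydro-2H-pyrrole, via iminophosphorane 13 (not isolated)
Conditions: PPh3, THF, rt then 65 °C
Reagents that add atoms: none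
Why: Staudinger reaction followed by intramolecular aza-Wittig closure forms the five-membered cyclic imine under neutral conditions that keep the MOM acetal.

Step 10
Reactants: 14 5-[2,4-bis(benzyloxy)-5-bromo-3-methoxy-6-(methoxymethoxy)phenyl]-3,4-dihydro-2H-pyrrole
Product: 15 (2R)-2-[2,4-bis(benzyloxy)-5-bromo-3-methoxy-6-(methoxymethoxy)phenyl]pyrrolidine
Conditions: imine reductase (IRED, (R)-2-arylpyrrolidine-selective, picked from an enantiocomplementary panel), NADP+ (cat.), glucose dehydrogenase, D-glucose, K2HPO4/KH2PO4 buffer pH 7.5, DMSO (15% v/v), 30 °C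
Reagents that add atoms: none
Why: In this biocatalytic asymmetric imine reduction the enzyme-bound NADPH delivers hydride to one face (Si) of the prochiral C=N, so the (R) stereocentre is set by catalyst control while glucose dehydrogenase regenerates the cofactor.

Step 11
Reactants: 15 (2R)-2-[2,4-bis(benzyloxy)-5-bromo-3-methoxy-6-(methoxymethoxy)phenyl]pyrrolidine
Product: 17 (2R)-2-[2,4-bis(benzyloxy)-5-bromo-3-methoxy-6-(methoxymethoxy)phenyl]-1-methylpyrrolidine, via N-methyleneiminium ion 16 (not isolated)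
Conditions: aq. HCHO, NaBH(OAc)3, ClCH2CH2Cl, rt
Reagents that add atoms: formaldehyde, C=O
Why: Reductive amination at nitrogen installs the N-methyl group at room temperature without touching the adjacent stereocentre.

Step 12
Reactants: 17 (2R)-2-[2,4-bis(benzyloxy)-5-bromo-3-methoxy-6-(methoxymethoxy)phenyl]-1-methylpyrrolidine; 18 N-methoxy-N-methylacetamide
Product: 20 1-{2,4-bis(benzyloxy)-3-methoxy-6-(methoxymethoxy)-5-[(2R)-1-methylpyrrolidin-2-yl]phenyl}ethan-1-one, via aryllithium 19 (not isolated)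
Conditions: n-BuLi, THF, −78 °C; then 18, −78 to −20 °C; aq. NH4Cl
Reagents that add atoms: none
Why: Fast bromine–lithium exchange at −78 °C (the tertiary amine and its benzylic C–H are inert) and Weinreb ketone synthesis give the aryl methyl ketone.

Step 13
Reactants: 20 1-{2,4-bis(benzyloxy)-3-methoxy-6-(methoxymethoxy)-5-[(2R)-1-methylpyrrolidin-2-yl]phenyl}ethan-1-one
Product: 21 1-{2,4-bis(benzyloxy)-6-hydroxy-3-methoxy-5-[(2R)-1-methylpyrrolidin-2-yl]phenyl}ethan-1-one
Conditions: conc. HCl (5 equiv), MeOH, rt; NaHCO3 work-up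
Reagents that add atoms: none
Why: Acid-catalysed acetal methanolysis removes only the MOM group (benzyl ethers are stable), freeing the one phenol that lies between the acetyl and pyrrolidinyl groups.

Step 14
Reactants: 21 1-{2,4-bis(benzyloxy)-6-hydroxy-3-methoxy-5-[(2R)-1-methylpyrrolidin-2-yl]phenyl}ethan-1-one; 22 4-(benzyloxy)benzoyl chloride
Product: 23 2-acetyl-3,5-bis(benzyloxy)-4-methoxy-6-[(2R)-1-methylpyrrolidin-2-yl]phenyl 4-(benzyloxy)benzoate
Conditions: Et3N, DMAP (cat.), CH2Cl2, 0 °C to rt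
Reagents that add atoms: none
Why: DMAP-catalysed O-acylation of the phenol gives the aryl ester needed for acyl transfer.

Step 15
Reactants: 23 2-acetyl-3,5-bis(benzyloxy)-4-methoxy-6-[(2R)-1-methylpyrrolidin-2-yl]phenyl 4-(benzyloxy)benzoate
Product: 24 1-{2,4-bis(benzyloxy)-6-hydroxy-3-methoxy-5-[(2R)-1-methylpyrrolidin-2-yl]phenyl}-3-[4-(benzyloxy)phenyl]propane-1,3-dione
Conditions: KOH (powdered), pyridine, 50 °C; AcOH quench
Reagents that add atoms: none
Why: Baker–Venkataraman rearrangement, an intramolecular Claisen-type O-to-C aroyl transfer from the ketone enolate, gives the 1,3-diketone and regenerates the phenol.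

Step 16
Reactants: 24 1-{2,4-bis(benzyloxy)-6-hydroxy-3-methoxy-5-[(2R)-1-methylpyrrolidin-2-yl]phenyl}-3-[4-(benzyloxy)phenyl]propane-1,3-dione
Product: 25 5,7-bis(benzyloxy)-2-[4-(benzyloxy)phenyl]-6-methoxy-8-[(2R)-1-methylpyrrolidin-2-yl]-4H-chromen-4-one
Conditions: H2SO4 (2 equiv), AcOH, 50 °C, short reaction time; NaHCO3 work-up
Reagents that add atoms: none
Why: Acid-catalysed cyclodehydration (hemiketal formation, loss of water) closes ring C through the only free phenol, the other ortho oxygen being benzylated, so the pyrrolidine ends up at C-8 and the methoxy group at C-6.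

Step 17
Reactants: 25 5,7-bis(benzyloxy)-2-[4-(benzyloxy)phenyl]-6-methoxy-8-[(2R)-1-methylpyrrolidin-2-yl]-4H-chromen-4-one
Product: 26 5,7-dihydroxy-2-(4-hydroxyphenyl)-6-methoxy-8-[(2R)-1-methylpyrrolidin-2-yl]-4H-chromen-4-one
Conditions: H2 (1 atm), 10% Pd/C, THF–MeOH, rt
Reagents that add atoms: none
Why: Catalytic hydrogenolysis cleaves the three O-benzyl ethers under neutral conditions at room temperature, which leaves the methyl ether, the flavone and the configurationally sensitive benzylic amine intact.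

The enantiomeric purity is checked by chiral HPLC at 15, 21, 25 and 26. After step 10, free-phenol intermediates are not heated.

**Compound list**
1 | methyl 3,5-dihydroxy-4-methoxybenzoate | COC(=O)c1cc(O)c(OC)c(O)c1 | starting material
2 | methyl 3,5-bis(benzyloxy)-4-methoxybenzoate | COC(=O)c1cc(OCc2ccccc2)c(OC)c(OCc3ccccc3)c1 | intermediate
3 | [3,5-bis(benzyloxy)-4-methoxyphenyl]methanol | OCc1cc(OCc2ccccc2)c(OC)c(OCc3ccccc3)c1 | intermediate
4 | 3,5-bis(benzyloxy)-4-methoxybenzaldehyde | O=Cc1cc(OCc2ccccc2)c(OC)c(OCc3ccccc3)c1 | intermediate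
5 | 3,5-bis(benzyloxy)-4-methoxyphenyl formate | O=COc1cc(OCc2ccccc2)c(OC)c(OCc3ccccc3)c1 | intermediate
6 | 3,5-bis(benzyloxy)-4-methoxyphenol | Oc1cc(OCc2ccccc2)c(OC)c(OCc3ccccc3)c1 | intermediate
7 | 1,3-bis(benzyloxy)-2-methoxy-5-(methoxymethoxy)benzene | COCOc1cc(OCc2ccccc2)c(OC)c(OCc3ccccc3)c1 | intermediate
8 | 1,3-bis(benzyloxy)-4,6-dibromo-2-methoxy-5-(methoxymethoxy)benzene | COCOc1c(Br)c(OCc2ccccc2)c(OC)c(OCc3ccccc3)c1Br | intermediate
9 | 4-chloro-N-methoxy-N-methylbutanamide | CON(C)C(=O)CCCCl | starting material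
10 | [2,4-bis(benzyloxy)-5-bromo-3-methoxy-6-(methoxymethoxy)phenyl]lithium | COCOc1c(Br)c(OCc2ccccc2)c(OC)c(OCc3ccccc3)c1[Li] | intermediate
11 | 1-[2,4-bis(benzyloxy)-5-bromo-3-methoxy-6-(methoxymethoxy)phenyl]-4-chlorobutan-1-one | COCOc1c(Br)c(OCc2ccccc2)c(OC)c(OCc3ccccc3)c1C(=O)CCCCl | intermediate
12 | 4-azido-1-[2,4-bis(benzyloxy)-5-bromo-3-methoxy-6-(methoxymethoxy)phenyl]butan-1-one | COCOc1c(Br)c(OCc2ccccc2)c(OC)c(OCc3ccccc3)c1C(=O)CCCN=[N+]=[N-] | intermediate
13 | 1-[2,4-bis(benzyloxy)-5-bromo-3-methoxy-6-(methoxymethoxy)phenyl]-4-[(triphenyl-λ5-phosphanylidene)amino]butan-1-one | COCOc1c(Br)c(OCc2ccccc2)c(OC)c(OCc3ccccc3)c1C(=O)CCCN=P(c4ccccc4)(c5ccccc5)c6ccccc6 | intermediate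
14 | 5-[2,4-bis(benzyloxy)-5-bromo-3-methoxy-6-(methoxymethoxy)phenyl]-3,4-dihydro-2H-pyrrole | COCOc1c(Br)c(OCc2ccccc2)c(OC)c(OCc3ccccc3)c1C4=NCCC4 | intermediate
15 | (2R)-2-[2,4-bis(benzyloxy)-5-bromo-3-methoxy-6-(methoxymethoxy)phenyl]pyrrolidine | COCOc1c(Br)c(OCc2ccccc2)c(OC)c(OCc3ccccc3)c1[C@H]4CCCN4 | intermediate
16 | (2R)-2-[2,4-bis(benzyloxy)-5-bromo-3-methoxy-6-(methoxymethoxy)phenyl]-1-methylidenepyrrolidin-1-ium | COCOc1c(Br)c(OCc2ccccc2)c(OC)c(OCc3ccccc3)c1[C@H]4CCC[N+]4=C | intermediate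
17 | (2R)-2-[2,4-bis(benzyloxy)-5-bromo-3-methoxy-6-(methoxymethoxy)phenyl]-1-methylpyrrolidine | COCOc1c(Br)c(OCc2ccccc2)c(OC)c(OCc3ccccc3)c1[C@H]4CCCN4C | intermediate
18 | N-methoxy-N-methylacetamide | CON(C)C(C)=O | starting material
19 | {2,4-bis(benzyloxy)-3-methoxy-6-(methoxymethoxy)-5-[(2R)-1-methylpyrrolidin-2-yl]phenyl}lithium | COCOc1c([Li])c(OCc2ccccc2)c(OC)c(OCc3ccccc3)c1[C@H]4CCCN4C | intermediate
20 | 1-{2,4-bis(benzyloxy)-3-methoxy-6-(methoxymethoxy)-5-[(2R)-1-methylpyrrolidin-2-yl]phenyl}ethan-1-one | COCOc1c(C(C)=O)c(OCc2ccccc2)c(OC)c(OCc3ccccc3)c1[C@H]4CCCN4C | intermediate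
21 | 1-{2,4-bis(benzyloxy)-6-hydroxy-3-methoxy-5-[(2R)-1-methylpyrrolidin-2-yl]phenyl}ethan-1-one | Oc1c(C(C)=O)c(OCc2ccccc2)c(OC)c(OCc3ccccc3)c1[C@H]4CCCN4C | intermediate
22 | 4-(benzyloxy)benzoyl chloride | O=C(Cl)c1ccc(OCc2ccccc2)cc1 | starting material
23 | 2-acetyl-3,5-bis(benzyloxy)-4-methoxy-6-[(2R)-1-methylpyrrolidin-2-yl]phenyl 4-(benzyloxy)benzoate | O=C(Oc1c(C(C)=O)c(OCc2ccccc2)c(OC)c(OCc3ccccc3)c1[C@H]4CCCN4C)c5ccc(OCc6ccccc6)cc5 | intermediate
24 | 1-{2,4-bis(benzyloxy)-6-hydroxy-3-methoxy-5-[(2R)-1-methylpyrrolidin-2-yl]phenyl}-3-[4-(benzyloxy)phenyl]propane-1,3-dione | Oc1c(C(=O)CC(=O)c5ccc(OCc6ccccc6)cc5)c(OCc2ccccc2)c(OC)c(OCc3ccccc3)c1[C@H]4CCCN4C | intermediate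
25 | 5,7-bis(benzyloxy)-2-[4-(benzyloxy)phenyl]-6-methoxy-8-[(2R)-1-methylpyrrolidin-2-yl]-4H-chromen-4-one | COc1c(OCc2ccccc2)c([C@H]3CCCN3C)c4oc(-c5ccc(OCc6ccccc6)cc5)cc(=O)c4c1OCc7ccccc7 | intermediate
26 | 5,7-dihydroxy-2-(4-hydroxyphenyl)-6-methoxy-8-[(2R)-1-methylpyrrolidin-2-yl]-4H-chromen-4-one | COc1c(O)c([C@H]2CCCN2C)c2oc(-c3ccc(O)cc3)cc(=O)c2c1O | target

**Totals**
Total step count: 17. Longest linear sequence: 17 steps (1 to 26); compounds 9, 18 and 22 are bought.

**Three steps most likely to fail**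

Step 10 (enzymatic reduction). The imine carbon of 14 sits between two ortho alkoxy groups and the substrate is large and lipophilic, so turnover or selectivity of the imine reductase may be poor. The fallback sets out from 14. The imine nitrogen is methylated with MeOTf (CH2Cl2, 0 °C) to give 5-[2,4-bis(benzyloxy)-5-bromo-3-methoxy-6-(methoxymethoxy)phenyl]-1-methyl-3,4-dihydro-2H-pyrrol-1-ium triflate F1. This iminium salt is then hydrogenated enantioselectively (H2, [Ir(cod)Cl]2 with a chiral bisphosphine such as SegPhos, ligand antipode selected for the (R)-amine), and NaHCO3 work-up gives 17. The route is rejoined at 17, with the stereocentre set by transition-metal asymmetric hydrogenation and the N-methyl group already in place.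

Step 12 (acetylation). The aryllithium 19 is flanked by two ortho alkoxy groups and may deprotonate the acetyl Weinreb amide instead of adding to it. The fallback sets out from 17. After the same Br/Li exchange, 19 is trapped with acetaldehyde (THF, −78 °C) to give 1-{2,4-bis(benzyloxy)-3-methoxy-6-(methoxymethoxy)-5-[(2R)-1-methylpyrrolidin-2-yl]phenyl}ethan-1-ol F2, an inconsequential mixture of carbinol epimers. Oxidation with MnO2 (CH2Cl2, rt) or Dess–Martin periodinane gives the ketone, and the route is rejoined at 20.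

Step 16 (cyclodehydration). Warm protic acid could erode the ee through reversible ionisation of the benzylic C–N bond on the electron-rich ring, or strip the 5-O-benzyl group early. The fallback sets out from 17 and closes ring C under base at room temperature.
- Commercial 1-(benzyloxy)-4-ethynylbenzene is formylated (n-BuLi, then DMF, THF, −78 °C) to 3-[4-(benzyloxy)phenyl]prop-2-ynal F3.
- Aryllithium 19 (from 17, n-BuLi, −78 °C) adds to it to give 1-{2,4-bis(benzyloxy)-3-methoxy-6-(methoxymethoxy)-5-[(2R)-1-methylpyrrolidin-2-yl]phenyl}-3-[4-(benzyloxy)phenyl]prop-2-yn-1-ol F4.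
- MnO2 oxidation gives 1-{2,4-bis(benzyloxy)-3-methoxy-6-(methoxymethoxy)-5-[(2R)-1-methylpyrrolidin-2-yl]phenyl}-3-[4-(benzyloxy)phenyl]prop-2-yn-1-one F5.
- Brief cold HCl/MeOH (0 °C) removes the MOM group to give 1-{2,4-bis(benzyloxy)-6-hydroxy-3-methoxy-5-[(2R)-1-methylpyrrolidin-2-yl]phenyl}-3-[4-(benzyloxy)phenyl]prop-2-yn-1-one F6.
- Cs2CO3 in acetone at rt (or Et2NH by way of the enaminone) effects 6-endo oxa-Michael cyclisation, and the route is rejoined at 25.

**Further compounds**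
F1 | step 10 | 5-[2,4-bis(benzyloxy)-5-bromo-3-methoxy-6-(methoxymethoxy)phenyl]-1-methyl-3,4-dihydro-2H-pyrrol-1-ium trifluoromethanesulfonate | COCOc1c(Br)c(OCc2ccccc2)c(OC)c(OCc3ccccc3)c1C4=[N+](C)CCC4.[O-]S(=O)(=O)C(F)(F)F
F2 | step 12 | 1-{2,4-bis(benzyloxy)-3-methoxy-6-(methoxymethoxy)-5-[(2R)-1-methylpyrrolidin-2-yl]phenyl}ethan-1-ol (carbinol epimers) | COCOc1c(C(C)O)c(OCc2ccccc2)c(OC)c(OCc3ccccc3)c1[C@H]4CCCN4C
F3 | step 16 | 3-[4-(benzyloxy)phenyl]prop-2-ynal | O=CC#Cc1ccc(OCc2ccccc2)cc1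
F4 | step 16 | 1-{2,4-bis(benzyloxy)-3-methoxy-6-(methoxymethoxy)-5-[(2R)-1-methylpyrrolidin-2-yl]phenyl}-3-[4-(benzyloxy)phenyl]prop-2-yn-1-ol (carbinol epimers) | COCOc1c(C(O)C#Cc5ccc(OCc6ccccc6)cc5)c(OCc2ccccc2)c(OC)c(OCc3ccccc3)c1[C@H]4CCCN4C
F5 | step 16 | 1-{2,4-bis(benzyloxy)-3-methoxy-6-(methoxymethoxy)-5-[(2R)-1-methylpyrrolidin-2-yl]phenyl}-3-[4-(benzyloxy)phenyl]prop-2-yn-1-one | COCOc1c(C(=O)C#Cc5ccc(OCc6ccccc6)cc5)c(OCc2ccccc2)c(OC)c(OCc3ccccc3)c1[C@H]4CCCN4C
F6 | step 16 | 1-{2,4-bis(benzyloxy)-6-hydroxy-3-methoxy-5-[(2R)-1-methylpyrrolidin-2-yl]phenyl}-3-[4-(benzyloxy)phenyl]prop-2-yn-1-one | Oc1c(C(=O)C#Cc5ccc(OCc6ccccc6)cc5)c(OCc2ccccc2)c(OC)c(OCc3ccccc3)c1[C@H]4CCCN4C
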